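Atoms are numbered along the chain from the alkyne CH (C1) to the ethyl CH3 (C15), with the ring oxygen between C6 and C12. Everything rests on the C6–C7–C8 segment of the oxocane, where C7 carries chlorine and C6 is the ether carbon: C7 with its chlorine is introduced as dichlorocarbene onto the C6=C8 enol ether of an oxepine. The key step ionises the 8,8-dichloro-2-oxabicyclo[5.1.0]octane, opens its shared C6–C8 bond to the eight-membered ring with a C7 chloroalkene, and lets a silyl enol ether trap the C6 oxocarbenium ion, creating C5–C6 and the C6 stereocentre at once. The precursor is that dichlorocyclopropane with an aryl ether at C9, the acetate at C10 and the silyloxypropyl chain at C12.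

Key step: step 12

Remarks on the chemistry (assumptions and corrections)
- Correction: the ring alkene formed in the key step has its ring carbons cis, but by the sequence rules it is (E), because chlorine outranks C6 on C7; it is named (E) below.
- Precursor design: the C9 oxygen is carried as a 4-methoxyphenyl ether, not a benzylic ether. It has no benzylic C–O bond for silver or silyl triflate to ionise, and its oxygen is a weaker donor toward C6 and toward iridium in step 13.
- Precursor design: the C13 oxygen is carried as a tert-butyldiphenylsilyl ether. Its bulk should disfavour capture of C6 by O13 and shield the upper face of C6 (the face of the C12 side chain).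
- Either face of carbene addition in step 11 leads to the same cation in step 12, because C6 and C8 both become sp2.
- Assumption: lithiated allyl 4-methoxyphenyl ether behaves like other allyl ethers in the alkoxyallylboration of step 6.

Step 1
Reactants: 1 methyl (S)-2-hydroxybutanoate
Product: 2 methyl (S)-2-[(tert-butyldiphenylsilyl)oxy]butanoate
Conditions: t-BuPh2SiCl, imidazole, DMF, rt
Reagents that add atoms: tert-butyl(chloro)diphenylsilane, CC(C)(C)[Si](Cl)(c1ccccc1)c1ccccc1
Why: Imidazole-promoted O-silylation of the secondary alcohol leaves the (S) centre (later C13) untouched and provides a bulky, non-chelating ether.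

Step 2
Reactants: 2 methyl (S)-2-[(tert-butyldiphenylsilyl)oxy]butanoate
Product: 3 (S)-2-[(tert-butyldiphenylsilyl)oxy]butanal
Conditions: i-Bu2AlH, CH2Cl2, −78 °C; aq. Rochelle salt
Reagents that add atoms: none
Why: Low-temperature i-Bu2AlH reduction of the ester stops at the aluminium hemiacetal, which releases the aldehyde on work-up without base and hence without epimerisation of the α-silyloxy centre.

Step 3
Reactants: 3 (S)-2-[(tert-butyldiphenylsilyl)oxy]butanal; 4 tert-butyl[(1-methoxyvinyl)oxy]dimethylsilane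
Product: 5 methyl (3R,4S)-4-[(tert-butyldiphenylsilyl)oxy]-3-hydroxyhexanoate
Conditions: BF3·OEt2, CH2Cl2, −78 °C
Reagents that add atoms: none
Why: Mukaiyama aldol addition in which the monodentate Lewis acid and the non-chelating α-silyloxy group enforce the Felkin–Anh (polar) transition state, so the ketene acetal adds anti to the silyloxy group and sets C12 as (R) (3,4-anti).

Step 4
Reactants: 5 methyl (3R,4S)-4-[(tert-butyldiphenylsilyl)oxy]-3-hydroxyhexanoate
Product: 6 methyl (3R,4S)-4-[(tert-butyldiphenylsilyl)oxy]-3-[(triethylsilyl)oxy]hexanoate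
Conditions: Et3SiOSO2CF3, 2,6-lutidine, CH2Cl2, −78 to 0 °C
Reagents that add atoms: triethylsilyl trifluoromethanesulfonate, CC[Si](CC)(CC)OS(=O)(=O)C(F)(F)F
Why: Silyl triflate and a hindered pyridine base silylate the hindered secondary alcohol cleanly, and the triethylsilyl ether can later be removed selectively beside the tert-butyldiphenylsilyl ether.

Step 5
Reactants: 6 methyl (3R,4S)-4-[(tert-butyldiphenylsilyl)oxy]-3-[(triethylsilyl)oxy]hexanoate
Product: 7 (3R,4S)-4-[(tert-butyldiphenylsilyl)oxy]-3-[(triethylsilyl)oxy]hexanal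
Conditions: i-Bu2AlH, CH2Cl2, −78 °C; aq. Rochelle salt
Reagents that add atoms: none
Why: Partial reduction of the β-silyloxy methyl ester with i-Bu2AlH at −78 °C gives the aldehyde through a tetrahedral aluminium intermediate that does not collapse before work-up.

Step 6
Reactants: 7 (3R,4S)-4-[(tert-butyldiphenylsilyl)oxy]-3-[(triethylsilyl)oxy]hexanal; 8 1-(allyloxy)-4-methoxybenzene
Product: 10 (3R,4R,6R,7S)-7-[(tert-butyldiphenylsilyl)oxy]-3-(4-methoxyphenoxy)-6-[(triethylsilyl)oxy]non-1-en-4-ol, via (Z)-aryloxyallyl-diisopinocampheylborane 9 (not isolated)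
Conditions: 8, s-BuLi, THF, −78 °C; (−)-Ipc2BOMe [from (+)-α-pinene]; BF3·OEt2; 7, −78 °C; then NaOH, H2O2
Reagents that add atoms: none
Why: Asymmetric γ-alkoxyallylboration with a diisopinocampheylborane: the lithiated allyl ether is Z-configured by internal O–Li coordination, the derived Z-allylborane reacts through a chair transition state to give the 3,4-syn pair, and the isopinocampheyl groups from (+)-α-pinene direct addition to the si face of the aldehyde, setting C10 as (R) and C9 as (R) under reagent control.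

Step 7
Reactants: 10 (3R,4R,6R,7S)-7-[(tert-butyldiphenylsilyl)oxy]-3-(4-methoxyphenoxy)-6-[(triethylsilyl)oxy]non-1-en-4-ol
Product: 11 (3R,4S,6R,7S)-7-[(tert-butyldiphenylsilyl)oxy]-3-(4-methoxyphenoxy)-6-[(triethylsilyl)oxy]non-1-en-4-yl acetate
Conditions: AcOH, PPh3, i-PrO2CN=NCO2i-Pr, toluene, 0 °C to rt
Reagents that add atoms: acetic acid, CC(=O)O
Why: Mitsunobu esterification, in which acetate displaces the alkoxyphosphonium ion in an SN2 step, inverts C10 to (S) and installs the acetate of the target in one operation.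

Step 8
Reactants: 11 (3R,4S,6R,7S)-7-[(tert-butyldiphenylsilyl)oxy]-3-(4-methoxyphenoxy)-6-[(triethylsilyl)oxy]non-1-en-4-yl acetate
Product: 12 (3R,4S,6R,7S)-7-[(tert-butyldiphenylsilyl)oxy]-6-hydroxy-3-(4-methoxyphenoxy)non-1-en-4-yl acetate
Conditions: pyridinium p-toluenesulfonate, MeOH/CH2Cl2, 0 °C
Reagents that add atoms: none
Why: Mild acid-catalysed methanolysis cleaves the triethylsilyl ether much faster than the tert-butyldiphenylsilyl ether and leaves acetate, aryl ether and alkene untouched.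

Step 9
Reactants: 12 (3R,4S,6R,7S)-7-[(tert-butyldiphenylsilyl)oxy]-6-hydroxy-3-(4-methoxyphenoxy)non-1-en-4-yl acetate
Product: 13 (3R,4S,6R,7S)-7-[(tert-butyldiphenylsilyl)oxy]-3-(4-methoxyphenoxy)-6-(vinyloxy)non-1-en-4-yl acetate
Conditions: Pd(OCOCF3)2, 4,7-diphenyl-1,10-phenanthroline, Et3N, n-BuOCH=CH2 (solvent), air, 75 °C
Reagents that add atoms: butyl vinyl ether, C=COCCCC
Why: Palladium-catalysed transfer vinylation (transetherification with an alkyl vinyl ether) converts the secondary alcohol into its vinyl ether under nearly neutral conditions without breaking the C12–O bond.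

Step 10
Reactants: 13 (3R,4S,6R,7S)-7-[(tert-butyldiphenylsilyl)oxy]-3-(4-methoxyphenoxy)-6-(vinyloxy)non-1-en-4-yl acetate
Product: 14 (2R,4S,5R)-2-{(S)-1-[(tert-butyldiphenylsilyl)oxy]propyl}-5-(4-methoxyphenoxy)-2,3,4,5-tetrahydrooxepin-4-yl acetate
Conditions: RuCl2(=CHPh)(PCy3)(H2IMes) (second-generation Grubbs catalyst), toluene, 70 °C
Reagents that add atoms: none
Why: Ring-closing metathesis between the terminal alkene and the vinyl ether closes the seven-membered cyclic enol ether with loss of ethylene, a known route to oxepine-type enol ethers.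

Step 11
Reactants: 14 (2R,4S,5R)-2-{(S)-1-[(tert-butyldiphenylsilyl)oxy]propyl}-5-(4-methoxyphenoxy)-2,3,4,5-tetrahydrooxepin-4-yl acetate
Product: 15 (1S,3R,5S,6R,7R)-3-{(S)-1-[(tert-butyldiphenylsilyl)oxy]propyl}-8,8-dichloro-6-(4-methoxyphenoxy)-2-oxabicyclo[5.1.0]octan-5-yl acetate
Conditions: Cl3CCO2Na, MeOCH2CH2OMe, reflux
Reagents that add atoms: sodium trichloroacetate, [Na+].[O-]C(=O)C(Cl)(Cl)Cl
Why: Thermal decarboxylation of the trichloroacetate salt releases dichlorocarbene under neutral conditions that spare the acetate, and its [2+1] cycloaddition to the electron-rich enol ether, expected anti to the C9 aryloxy group, gives the cis-fused dichlorocyclopropane.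

Step 12
Reactants: 15 (1S,3R,5S,6R,7R)-3-{(S)-1-[(tert-butyldiphenylsilyl)oxy]propyl}-8,8-dichloro-6-(4-methoxyphenoxy)-2-oxabicyclo[5.1.0]octan-5-yl acetate; 16 trimethyl(vinyloxy)silane
Product: 18 (2S,3E,5R,6S,8R)-8-{(S)-1-[(tert-butyldiphenylsilyl)oxy]propyl}-3-chloro-5-(4-methoxyphenoxy)-2-(2-oxoethyl)-5,6,7,8-tetrahydro-2H-oxocin-6-yl acetate, via chloroallyl oxocarbenium triflate 17 (not isolated)
Conditions: AgOSO2CF3, 2,6-di-tert-butyl-4-methylpyridine, 4 Å molecular sieves, toluene, 50 °C, 16 added in portions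
Reagents that add atoms: none
Why: Proposed new method: Silver assists loss of the endo chloride while the C6–C8 bond opens in a concerted two-electron disrotatory electrocyclic process, pushed by the ring-oxygen lone pair, to give the 2-chloroallyl cation 17, whose charge sits mainly on C6 as an oxocarbenium ion; the enol ether carbon of 16 then adds to C6 and loss of silyl triflate leaves the aldehyde. The closest known reaction types are the silver- or base-promoted ring expansion of gem-dihalocyclopropanated glycals and related cyclic enol ethers with capture by alcohols or carboxylates, and the Lewis-acid addition of silyl enol ethers to cyclic oxocarbenium ions; carbon capture in the same flask and in an eight-membered ring is the extension. No end-to-end cyclisation is involved: the oxocene is produced by ring expansion when the bond shared by the three- and seven-membered rings breaks. Only the endo chloride can leave, because its departure turns the ring bonds inward and gives the cis ring alkene (E by the sequence rules) that an eight-membered ring can hold, and the exo chlorine stays on C7. Regioselectivity for C6 over C8 follows from oxygen stabilisation of the cation at C6. The new C6 stereocentre is set by substrate control, attack being needed on the face opposite the C12 side chain, which flanks the ring oxygen and carries the bulky silyl ether; this facial preference is the one selectivity the substrate does not guarantee.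

Step 13
Reactants: 18 (2S,3E,5R,6S,8R)-8-{(S)-1-[(tert-butyldiphenylsilyl)oxy]propyl}-3-chloro-5-(4-methoxyphenoxy)-2-(2-oxoethyl)-5,6,7,8-tetrahydro-2H-oxocin-6-yl acetate
Product: 19 (2S,3S,5R,6S,8R)-8-{(S)-1-[(tert-butyldiphenylsilyl)oxy]propyl}-3-chloro-5-(4-methoxyphenoxy)-2-(2-oxoethyl)oxocan-6-yl acetate
Conditions: H2 (1 atm), [Ir(cod)(PCy3)(C5H5N)]PF6, CH2Cl2, 0 °C to rt
Reagents that add atoms: none
Why: Homogeneous iridium-catalysed hydrogenation should add H2 syn to the chloroalkene from the face opposite the two allylic substituents (the C6 side chain, pushed pseudoaxial by strain against the vinylic chlorine, and the C9 aryloxy group), which places hydrogen on the upper face of C7 and gives (7S), while the cationic catalyst is not expected to cleave the C–Cl bond or reduce the aldehyde.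

Step 14
Reactants: 19 (2S,3S,5R,6S,8R)-8-{(S)-1-[(tert-butyldiphenylsilyl)oxy]propyl}-3-chloro-5-(4-methoxyphenoxy)-2-(2-oxoethyl)oxocan-6-yl acetate
Product: 20 (2S,3S,5R,6S,8R)-8-{(S)-1-[(tert-butyldiphenylsilyl)oxy]propyl}-3-chloro-2-[(E)-3-iodoallyl]-5-(4-methoxyphenoxy)oxocan-6-yl acetate
Conditions: CHI3, CrCl2, THF, 0 °C
Reagents that add atoms: iodoform, IC(I)I
Why: Takai olefination, in which the geminal dichromium reagent from iodoform adds to the aldehyde and eliminates to the (E)-vinyl iodide under non-basic conditions that avoid β-elimination of the ring oxygen.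

Step 15
Reactants: 20 (2S,3S,5R,6S,8R)-8-{(S)-1-[(tert-butyldiphenylsilyl)oxy]propyl}-3-chloro-2-[(E)-3-iodoallyl]-5-(4-methoxyphenoxy)oxocan-6-yl acetate; 21 ethynyltrimethylsilane
Product: 22 (2S,3S,5R,6S,8R)-8-{(S)-1-[(tert-butyldiphenylsilyl)oxy]propyl}-3-chloro-5-(4-methoxyphenoxy)-2-[(E)-5-(trimethylsilyl)pent-2-en-4-yn-1-yl]oxocan-6-yl acetate
Conditions: Pd(PPh3)4, CuI, Et3N, THF, rt
Reagents that add atoms: none
Why: Sonogashira coupling of the vinyl iodide with the terminal alkyne proceeds with retention of the E geometry and tolerates the secondary chloride, acetate and silyl ether.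

Step 16
Reactants: 22 (2S,3S,5R,6S,8R)-8-{(S)-1-[(tert-butyldiphenylsilyl)oxy]propyl}-3-chloro-5-(4-methoxyphenoxy)-2-[(E)-5-(trimethylsilyl)pent-2-en-4-yn-1-yl]oxocan-6-yl acetate
Product: 23 (2S,3S,5R,6S,8R)-8-{(S)-1-[(tert-butyldiphenylsilyl)oxy]propyl}-3-chloro-5-hydroxy-2-[(E)-5-(trimethylsilyl)pent-2-en-4-yn-1-yl]oxocan-6-yl acetate
Conditions: (NH4)2Ce(NO3)6, MeCN/H2O, 0 °C
Reagents that add atoms: none
Why: Oxidative cleavage of the 4-methoxyphenyl ether by tetravalent cerium (to benzoquinone) frees the C9 alcohol without breaking the C9–O bond, so the (R) configuration is kept.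

Step 17
Reactants: 23 (2S,3S,5R,6S,8R)-8-{(S)-1-[(tert-butyldiphenylsilyl)oxy]propyl}-3-chloro-5-hydroxy-2-[(E)-5-(trimethylsilyl)pent-2-en-4-yn-1-yl]oxocan-6-yl acetate
Product: 24 (2S,3S,5S,6S,8R)-8-{(S)-1-[(tert-butyldiphenylsilyl)oxy]propyl}-3,5-dichloro-2-[(E)-5-(trimethylsilyl)pent-2-en-4-yn-1-yl]oxocan-6-yl acetate
Conditions: CCl4, P(n-C8H17)3, toluene, 70 °C
Reagents that add atoms: tetrachloromethane, ClC(Cl)(Cl)Cl
Why: Appel-type deoxychlorination, in which chloride displaces the alkoxyphosphonium group by SN2 with inversion to give (9S), while the neighbouring acetate, being on the same face as the leaving group, cannot take part from the rear.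

Step 18
Reactants: 24 (2S,3S,5S,6S,8R)-8-{(S)-1-[(tert-butyldiphenylsilyl)oxy]propyl}-3,5-dichloro-2-[(E)-5-(trimethylsilyl)pent-2-en-4-yn-1-yl]oxocan-6-yl acetate
Product: 25 (2S,3S,5S,6S,8R)-3,5-dichloro-8-[(S)-1-hydroxypropyl]-2-[(E)-pent-2-en-4-yn-1-yl]oxocan-6-yl acetate
Conditions: n-Bu4NF, AcOH, THF, rt
Reagents that add atoms: none
Why: Fluoride cleaves both the O–Si bond at C13 and the alkynyl C–Si bond, and acetic acid buffering suppresses acetate migration and elimination of the chlorides.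

Step 19
Reactants: 25 (2S,3S,5S,6S,8R)-3,5-dichloro-8-[(S)-1-hydroxypropyl]-2-[(E)-pent-2-en-4-yn-1-yl]oxocan-6-yl acetate
Product: 26 (2S,3S,5S,6S,8R)-8-[(R)-1-bromopropyl]-3,5-dichloro-2-[(E)-pent-2-en-4-yn-1-yl]oxocan-6-yl acetate (CNP0251465.3)
Conditions: CBr4, P(n-C8H17)3, toluene, 70 °C
Reagents that add atoms: tetrabromomethane, BrC(Br)(Br)Br
Why: Appel-type deoxybromination of the side-chain alcohol proceeds by SN2 with inversion, converting the (13S) alcohol into the (13R) bromide of the target.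

Compound list
1 | methyl (S)-2-hydroxybutanoate | CC[C@H](O)C(=O)OC | starting material
2 | methyl (S)-2-[(tert-butyldiphenylsilyl)oxy]butanoate | CC[C@H](O[Si](c1ccccc1)(c1ccccc1)C(C)(C)C)C(=O)OC | intermediate
3 | (S)-2-[(tert-butyldiphenylsilyl)oxy]butanal | CC[C@H](O[Si](c1ccccc1)(c1ccccc1)C(C)(C)C)C=O | intermediate
4 | tert-butyl[(1-methoxyvinyl)oxy]dimethylsilane | C=C(OC)O[Si](C)(C)C(C)(C)C | starting material
5 | methyl (3R,4S)-4-[(tert-butyldiphenylsilyl)oxy]-3-hydroxyhexanoate | CC[C@H](O[Si](c1ccccc1)(c1ccccc1)C(C)(C)C)[C@H](O)CC(=O)OC | intermediate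
6 | methyl (3R,4S)-4-[(tert-butyldiphenylsilyl)oxy]-3-[(triethylsilyl)oxy]hexanoate | CC[C@H](O[Si](c1ccccc1)(c1ccccc1)C(C)(C)C)[C@H](O[Si](CC)(CC)CC)CC(=O)OC | intermediate
7 | (3R,4S)-4-[(tert-butyldiphenylsilyl)oxy]-3-[(triethylsilyl)oxy]hexanal | CC[C@H](O[Si](c1ccccc1)(c1ccccc1)C(C)(C)C)[C@H](O[Si](CC)(CC)CC)CC=O | intermediate
8 | 1-(allyloxy)-4-methoxybenzene | C=CCOc1ccc(OC)cc1 | starting material
9 | [(Z)-3-(4-methoxyphenoxy)allyl]diisopinocampheylborane, isopinocampheyl groups from (+)-α-pinene | COc1ccc(O/C=C\CB([C@@H]2C[C@@H]3C[C@H]([C@H]2C)C3(C)C)[C@@H]2C[C@@H]3C[C@H]([C@H]2C)C3(C)C)cc1 | intermediate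
10 | (3R,4R,6R,7S)-7-[(tert-butyldiphenylsilyl)oxy]-3-(4-methoxyphenoxy)-6-[(triethylsilyl)oxy]non-1-en-4-ol | CC[C@H](O[Si](c1ccccc1)(c1ccccc1)C(C)(C)C)[C@H](O[Si](CC)(CC)CC)C[C@@H](O)[C@H](Oc1ccc(OC)cc1)C=C | intermediate
11 | (3R,4S,6R,7S)-7-[(tert-butyldiphenylsilyl)oxy]-3-(4-methoxyphenoxy)-6-[(triethylsilyl)oxy]non-1-en-4-yl acetate | CC[C@H](O[Si](c1ccccc1)(c1ccccc1)C(C)(C)C)[C@H](O[Si](CC)(CC)CC)C[C@H](OC(C)=O)[C@H](Oc1ccc(OC)cc1)C=C | intermediate
12 | (3R,4S,6R,7S)-7-[(tert-butyldiphenylsilyl)oxy]-6-hydroxy-3-(4-methoxyphenoxy)non-1-en-4-yl acetate | CC[C@H](O[Si](c1ccccc1)(c1ccccc1)C(C)(C)C)[C@H](O)C[C@H](OC(C)=O)[C@H](Oc1ccc(OC)cc1)C=C | intermediate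
13 | (3R,4S,6R,7S)-7-[(tert-butyldiphenylsilyl)oxy]-3-(4-methoxyphenoxy)-6-(vinyloxy)non-1-en-4-yl acetate | CC[C@H](O[Si](c1ccccc1)(c1ccccc1)C(C)(C)C)[C@H](OC=C)C[C@H](OC(C)=O)[C@H](Oc1ccc(OC)cc1)C=C | intermediate
14 | (2R,4S,5R)-2-{(S)-1-[(tert-butyldiphenylsilyl)oxy]propyl}-5-(4-methoxyphenoxy)-2,3,4,5-tetrahydrooxepin-4-yl acetate | CC[C@H](O[Si](c1ccccc1)(c1ccccc1)C(C)(C)C)[C@H]1C[C@H](OC(C)=O)[C@H](Oc2ccc(OC)cc2)C=CO1 | intermediate
15 | (1S,3R,5S,6R,7R)-3-{(S)-1-[(tert-butyldiphenylsilyl)oxy]propyl}-8,8-dichloro-6-(4-methoxyphenoxy)-2-oxabicyclo[5.1.0]octan-5-yl acetate | ClC1(Cl)[C@H]2O[C@@H]([C@@H](O[Si](c3ccccc3)(c3ccccc3)C(C)(C)C)CC)C[C@H](OC(C)=O)[C@H](Oc3ccc(OC)cc3)[C@@H]12 | intermediate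
16 | trimethyl(vinyloxy)silane | C=CO[Si](C)(C)C | starting material
17 | (3E,5R,6S,8R)-6-acetoxy-8-{(S)-1-[(tert-butyldiphenylsilyl)oxy]propyl}-3-chloro-5-(4-methoxyphenoxy)-5,6,7,8-tetrahydrooxocin-1-ium trifluoromethanesulfonate (2-chloroallyl oxocarbenium ion) | Cl/C1=C/[C@@H](Oc2ccc(OC)cc2)[C@@H](OC(C)=O)C[C@H]([C@@H](O[Si](c2ccccc2)(c2ccccc2)C(C)(C)C)CC)[O+]=C1.[O-]S(=O)(=O)C(F)(F)F | intermediate
18 | (2S,3E,5R,6S,8R)-8-{(S)-1-[(tert-butyldiphenylsilyl)oxy]propyl}-3-chloro-5-(4-methoxyphenoxy)-2-(2-oxoethyl)-5,6,7,8-tetrahydro-2H-oxocin-6-yl acetate | Cl/C1=C/[C@@H](Oc2ccc(OC)cc2)[C@@H](OC(C)=O)C[C@H]([C@@H](O[Si](c2ccccc2)(c2ccccc2)C(C)(C)C)CC)O[C@H]1CC=O | intermediate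
19 | (2S,3S,5R,6S,8R)-8-{(S)-1-[(tert-butyldiphenylsilyl)oxy]propyl}-3-chloro-5-(4-methoxyphenoxy)-2-(2-oxoethyl)oxocan-6-yl acetate | O=CC[C@@H]1O[C@@H]([C@@H](O[Si](c2ccccc2)(c2ccccc2)C(C)(C)C)CC)C[C@H](OC(C)=O)[C@H](Oc2ccc(OC)cc2)C[C@@H]1Cl | intermediate
20 | (2S,3S,5R,6S,8R)-8-{(S)-1-[(tert-butyldiphenylsilyl)oxy]propyl}-3-chloro-2-[(E)-3-iodoallyl]-5-(4-methoxyphenoxy)oxocan-6-yl acetate | I/C=C/C[C@@H]1O[C@@H]([C@@H](O[Si](c2ccccc2)(c2ccccc2)C(C)(C)C)CC)C[C@H](OC(C)=O)[C@H](Oc2ccc(OC)cc2)C[C@@H]1Cl | intermediate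
21 | ethynyltrimethylsilane | C#C[Si](C)(C)C | starting material
22 | (2S,3S,5R,6S,8R)-8-{(S)-1-[(tert-butyldiphenylsilyl)oxy]propyl}-3-chloro-5-(4-methoxyphenoxy)-2-[(E)-5-(trimethylsilyl)pent-2-en-4-yn-1-yl]oxocan-6-yl acetate | C[Si](C)(C)C#C/C=C/C[C@@H]1O[C@@H]([C@@H](O[Si](c2ccccc2)(c2ccccc2)C(C)(C)C)CC)C[C@H](OC(C)=O)[C@H](Oc2ccc(OC)cc2)C[C@@H]1Cl | intermediate
23 | (2S,3S,5R,6S,8R)-8-{(S)-1-[(tert-butyldiphenylsilyl)oxy]propyl}-3-chloro-5-hydroxy-2-[(E)-5-(trimethylsilyl)pent-2-en-4-yn-1-yl]oxocan-6-yl acetate | C[Si](C)(C)C#C/C=C/C[C@@H]1O[C@@H]([C@@H](O[Si](c2ccccc2)(c2ccccc2)C(C)(C)C)CC)C[C@H](OC(C)=O)[C@H](O)C[C@@H]1Cl | intermediate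
24 | (2S,3S,5S,6S,8R)-8-{(S)-1-[(tert-butyldiphenylsilyl)oxy]propyl}-3,5-dichloro-2-[(E)-5-(trimethylsilyl)pent-2-en-4-yn-1-yl]oxocan-6-yl acetate | C[Si](C)(C)C#C/C=C/C[C@@H]1O[C@@H]([C@@H](O[Si](c2ccccc2)(c2ccccc2)C(C)(C)C)CC)C[C@H](OC(C)=O)[C@@H](Cl)C[C@@H]1Cl | intermediate
25 | (2S,3S,5S,6S,8R)-3,5-dichloro-8-[(S)-1-hydroxypropyl]-2-[(E)-pent-2-en-4-yn-1-yl]oxocan-6-yl acetate | C#C/C=C/C[C@@H]1O[C@@H]([C@@H](O)CC)C[C@H](OC(C)=O)[C@@H](Cl)C[C@@H]1Cl | intermediate
26 | (2S,3S,5S,6S,8R)-8-[(R)-1-bromopropyl]-3,5-dichloro-2-[(E)-pent-2-en-4-yn-1-yl]oxocan-6-yl acetate (CNP0251465.3) | C#C/C=C/C[C@@H]1O[C@@H]([C@H](Br)CC)C[C@H](OC(C)=O)[C@@H](Cl)C[C@@H]1Cl | target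

Total step count: 19. Longest linear sequence: 19 steps (from 1; compounds 4, 8, 16 and 21 are commercial).

Steps most likely to fail

Step 12 (proposed new method). Ionisation of the C–Cl bond may be too slow below the temperature at which silyl triflate makes the enol ether condense with the product aldehyde. The nucleophile may also fail to discriminate the two faces of C6. The fallback uses known chemistry and sets out from 15. Silver-acetate-promoted ring expansion with capture by acetate (AgOCOCH3, NaOCOCH3, AcOH/toluene, heat) should give the anomeric acetate (3E,5R,6S,8R)-8-{(S)-1-[(tert-butyldiphenylsilyl)oxy]propyl}-3-chloro-5-(4-methoxyphenoxy)-5,6,7,8-tetrahydro-2H-oxocine-2,6-diyl diacetate F1. This acetate is then treated with 16 and BF3·OEt2 in CH2Cl2 at −78 °C, a Lewis-acid substitution of a glycosyl-type acetate by a silyl enol ether, which returns to the route at 18 and separates the hot ionisation from the C–C bond formation.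

Step 13. Hydrogen may be delivered from the lower face after coordination of iridium to the aldehyde, acetate or ether oxygens, and the C–Cl bond may be hydrogenolysed. The fallback sets out from 18 and returns at 19. It is a metal-free diimide reduction (KO2CN=NCO2K, AcOH, pyridine/MeOH, rt), a concerted syn transfer of two hydrogens governed by steric approach only, with no coordination and no insertion into C–Cl. No new compound is involved (F0).

Step 17. The ring oxygen may participate across the ring, or E2 elimination may occur within the hot alkoxyphosphonium ion pair, leading to retention, ring contraction or an alkene. The fallback sets out from 23. Esterification with ClCH2SO2Cl and pyridine in CH2Cl2 at 0 °C gives the chloromethanesulfonate (2S,3S,5R,6S,8R)-8-{(S)-1-[(tert-butyldiphenylsilyl)oxy]propyl}-3-chloro-5-{[(chloromethyl)sulfonyl]oxy}-2-[(E)-5-(trimethylsilyl)pent-2-en-4-yn-1-yl]oxocan-6-yl acetate F2. LiCl in DMF at room temperature then displaces this isolated sulfonate bimolecularly, with external chloride at high concentration, and returns to the route at 24.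

Further compounds
F1 | step 12 | (3E,5R,6S,8R)-8-{(S)-1-[(tert-butyldiphenylsilyl)oxy]propyl}-3-chloro-5-(4-methoxyphenoxy)-5,6,7,8-tetrahydro-2H-oxocine-2,6-diyl diacetate (both C2 epimers) | Cl/C1=C/[C@@H](Oc2ccc(OC)cc2)[C@@H](OC(C)=O)C[C@H]([C@@H](O[Si](c2ccccc2)(c2ccccc2)C(C)(C)C)CC)OC1OC(C)=O
F0 | step 13 | none | none
F2 | step 17 | (2S,3S,5R,6S,8R)-8-{(S)-1-[(tert-butyldiphenylsilyl)oxy]propyl}-3-chloro-5-{[(chloromethyl)sulfonyl]oxy}-2-[(E)-5-(trimethylsilyl)pent-2-en-4-yn-1-yl]oxocan-6-yl acetate | C[Si](C)(C)C#C/C=C/C[C@@H]1O[C@@H]([C@@H](O[Si](c2ccccc2)(c2ccccc2)C(C)(C)C)CC)C[C@H](OC(C)=O)[C@H](OS(=O)(=O)CCl)C[C@@H]1Cl
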